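Plan (eudesmane numbering)
1. Retrosynthesis: the C5–OOH group and the C4=C15 bond are removed together (Schenck ene, back to the C4=C5 alkene 19). The C3 angelate, the C3 carbinol (back to the enone) and the C12 ester (back to isopropenyl) follow, which leads to (+)-α-cyperone 11.
2. Ring A of 11 is cut at C1–C10 and C3–C4. C1–C2–C3(O) is acrolein. C10–C5–C4 is an allyl unit centred on the ring-fusion carbon C5, and its two ends attack in turn while the double bond walks C5=C10 → C4=C5 → C5=C6.
3. Enabling feature: C6 is next to C5, and C7 carries the C11 isopropyl unit. A temporary C6–C11 bond (gem-dimethylcyclopropane on ring B, carene skeleton) makes C5=C10 a vinylcyclopropane. This polarises the alkene for attack at C10, shields the β face, hides the isopropenyl group, and ends the cascade by strain-releasing ring opening.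
4. Forward order: ring B comes from (R)-carvone. The cyclopropane is closed (steps 1–2), C4–C15 is attached to C5 (steps 3–4), and ring A is closed while the cyclopropane opens (step 5). Redox and ester adjustments follow (steps 6–11), then oxygenation (step 12).
5. Stereochemistry: C7 from (R)-carvone; C10 from the cyclopropane-shielded face in step 5; C3 from axial hydride delivery; C5 from α-face attack of singlet oxygen anti to the C14 methyl group; the Z alkene from angelic acid.

Key step: step 5

Remark: eudesmane numbering is used for every intermediate (ring A = C1–C5 and C10; ring B = C5–C10; C14 on C10; C15 on C4; C11–C13 on C7), β is the face of the C14 methyl group, the target is (3S,5S,7R,10S), and 9 and 10 are carried on as C3/C4 epimer mixtures because step 6 erases both centres.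

Step 1
Reactants: 1 (R)-(−)-carvone
Product: 2 (5R)-5-(2-chloropropan-2-yl)-2-methylcyclohex-2-en-1-one (carvone hydrochloride)
Conditions: HCl (g), Et2O, 0 °C
Reagents that add atoms: hydrogen chloride, Cl
Why: Markovnikov hydrochlorination; the electron-rich 1,1-disubstituted alkene is protonated to the tertiary C11 cation much faster than the enone alkene, and C7 is untouched.

Step 2
Reactants: 2 carvone hydrochloride
Product: 3 (1S,6R)-3,7,7-trimethylbicyclo[4.1.0]hept-3-en-2-one (car-3-en-2-one)
Conditions: KOt-Bu, THF, 0 °C
Reagents that add atoms: none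
Why: Intramolecular enolate alkylation (3-exo-tet), a well-precedented entry from carvone to the carene skeleton; the C6 enolate displaces the C11 chloride, and the three-membered ring can only be cis-fused, so C7 sets C6.

Step 3
Reactants: 3 car-3-en-2-one
Product: 5 (1S,6R)-3,7,7-trimethylbicyclo[4.1.0]hept-2-en-2-yl trifluoromethanesulfonate, via lithium enolate 4 (not isolated)
Conditions: LiBH(s-Bu)3, THF, −78 °C; then PhNTf2, −78 °C → rt
Reagents that add atoms: N-phenylbis(trifluoromethanesulfonimide), O=S(=O)(N(c1ccccc1)S(=O)(=O)C(F)(F)F)C(F)(F)F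
Why: Conjugate hydride addition at C9 gives regiospecifically the tetrasubstituted C5=C10 enolate, which is trapped on oxygen (reductive enolate triflation); no stereocentre is formed and the cyclopropane is not conjugated with the enolate.

Step 4
Reactants: 5 alkenyl triflate
Product: 6 (1S,6R)-2-ethyl-3,7,7-trimethylbicyclo[4.1.0]hept-2-ene (2-ethyl-2-carene)
Conditions: EtMgBr, Fe(acac)3 (5 mol %), THF/NMP, −20 °C → 0 °C
Reagents that add atoms: ethylmagnesium bromide, CC[Mg]Br
Why: Iron-catalysed Kumada-type cross-coupling of an alkenyl triflate with an alkyl Grignard reagent, fast enough at low temperature to outrun β-hydride elimination; it attaches C4–C15 to C5 and leaves both stereocentres alone.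

Step 5
Reactants: 6 2-ethyl-2-carene; 7 acrolein
Product: 9 (4aS,7R)-1,4a-dimethyl-7-(prop-1-en-2-yl)-1,2,3,4,4a,5,6,7-octahydronaphthalen-2-ol (eudesma-5,11-dien-3-ol; C3/C4 epimers), via ene-adduct aldehyde 8 (not isolated)
Conditions: acrolein (1.05 equiv), Me2AlCl (2.5 equiv), 2,6-di-tert-butyl-4-methylpyridine (1.2 equiv), CH2Cl2, −78 °C → 0 °C; then cold 1 M HCl
Reagents that add atoms: none
Why: Proposed new method: the β-carbon C1 of Me2AlCl-bound acrolein is attacked by C10 of the C5=C10 alkene and a C4 hydrogen shifts to C2 (conjugate ene reaction) to give aldehyde 8 with a C4=C5 ethylidene group; its Al-bound carbonyl carbon C3 is then attacked by C4, the charge building on C5 passes into the aligned C6–C11 bond, the cyclopropane opens with release of its strain to leave C5=C6, and the tertiary C11 cation loses a methyl proton to the hindered pyridine to give the isopropenyl group. The closest known reaction type is the Me2AlCl-promoted sequential ene annulation of alkylidenecycloalkanes with acrolein (conjugate ene reaction, then type 1 intramolecular carbonyl-ene reaction), joined here to the known cyclopropylcarbinyl-to-homoallyl opening of 2-carenes by electrophiles. Ring A closes as a six-membered ring, exo with respect to the C3=O bond and endo with respect to the C4=C5 bond, through a chair-like array of C10–C1–C2–C3. C10 is set by the endo methyl group of the CMe2 bridge, which covers the β face of ring B so that C1 arrives on the α face anti to C11 (a free equatorial isopropenyl group would favour the opposite face), C7 is carried over from carvone, and C3 and C4 need no control because step 6 erases them. The step needs regioselectivity (C10 over C5, secured because only attack at C10 puts the charge on C5 next to the cyclopropane), chemoselectivity (no nucleophilic 1,1-disubstituted alkene may be present while acrolein is, secured because the isopropenyl group stays masked until ring A is closed) and correct timing (proton shift inside the tight first zwitterion before ring opening, favoured in CH2Cl2 at low temperature, where moving the charge out to C11 is costly, whereas in the second stage C5 has no transferable neighbouring hydrogen and ring opening is the only outlet).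

Step 6
Reactants: 9 eudesma-5,11-dien-3-ol
Product: 11 (+)-α-cyperone [(4aS,7R)-1,4a-dimethyl-7-(prop-1-en-2-yl)-4,4a,5,6,7,8-hexahydronaphthalen-2(3H)-one], via deconjugated enone 10 (not isolated)
Conditions: Al(Oi-Pr)3 (0.3 equiv), cyclohexanone, toluene, reflux
Reagents that add atoms: none
Why: Oppenauer oxidation; hydride transfer from C3 to cyclohexanone gives the β,γ-enone 10, which the aluminium alkoxide moves into conjugation through its dienolate, as in the classical conversion of 5-en-3-ols into 4-en-3-ones, so the C3 and C4 centres vanish while C7 and C10 are untouched.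

Step 7
Reactants: 11 (+)-α-cyperone
Product: 13 3-oxoeudesma-4,11(13)-dien-12-al, via allylic alcohol 12 (not isolated)
Conditions: SeO2 (0.3 equiv), t-BuOOH, CH2Cl2, rt; crude product, then Dess–Martin periodinane, CH2Cl2, 0 °C → rt
Reagents that add atoms: tert-butyl hydroperoxide, CC(C)(C)OO
Why: Selenium dioxide allylic oxidation (ene reaction, then 2,3-sigmatropic shift) acts on the only electron-rich alkene, the isopropenyl group, while the enone alkene is deactivated, and the Dess–Martin oxidation converges alcohol 12 and any aldehyde already formed to 13.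

Step 8
Reactants: 13 enal
Product: 14 3-oxoeudesma-4,11(13)-dien-12-oic acid
Conditions: NaClO2, NaH2PO4, 2-methyl-2-butene, t-BuOH/H2O, 0 °C → rt
Reagents that add atoms: sodium chlorite, [Na+].[O-]Cl=O
Why: Pinnick oxidation; it converts the α-substituted acrolein into the acrylic acid without touching the enone, and the scavenger alkene removes HOCl.

Step 9
Reactants: 14 acid
Product: 15 methyl 3-oxoeudesma-4,11(13)-dien-12-oate
Conditions: MeI, K2CO3, DMF, rt
Reagents that add atoms: iodomethane, CI
Why: SN2 O-alkylation of the carboxylate; the base is too weak to enolise the enone productively and no stereocentre is affected.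

Step 10
Reactants: 15 keto ester
Product: 16 methyl 3β-hydroxyeudesma-4,11(13)-dien-12-oate
Conditions: NaBH4, CeCl3·7H2O, MeOH, −40 °C
Reagents that add atoms: none
Why: Luche reduction; 1,2-selective hydride delivery to the enone (the acrylate is left alone at low temperature) takes place axially from the α face, opposite the C14 methyl group, and should give the equatorial 3β (3S) alcohol, as with 4-en-3-ones that carry a 10β-methyl group.

Step 11
Reactants: 16 allylic alcohol; 17 angelic acid
Product: 19 methyl 3β-angeloyloxyeudesma-4,11(13)-dien-12-oate, via mixed anhydride 18 (not isolated)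
Conditions: 17, 2,4,6-trichlorobenzoyl chloride, Et3N, toluene, rt; then 16, 80 °C (no DMAP)
Reagents that add atoms: none
Why: Yamaguchi-type mixed-anhydride esterification run without a nucleophilic catalyst, the usual way to transfer the angeloyl group without Z-to-E isomerisation to the tiglate; C3 keeps its configuration because only the O–H bond reacts.

Step 12
Reactants: 19 angelate
Product: 20 methyl 3β-angeloyloxy-5α-hydroperoxyeudesma-4(15),11(13)-dien-12-oate (target)
Conditions: O2, tetraphenylporphyrin (cat.), visible light, CH2Cl2, −20 °C; no reductive work-up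
Reagents that add atoms: dioxygen, O=O
Why: Schenck ene reaction; singlet oxygen attacks only the electron-rich tetrasubstituted C4=C5 alkene (both conjugated esters are electron-poor) from the α face anti to the axial C14 methyl group, so that oxygen binds to C5 as the axial 5α substituent, and abstraction of a C15 hydrogen geminal to the bulky, electron-withdrawing C3 acyloxy carbon moves the double bond to C4=C15.

Compound list
1 | (R)-(−)-carvone | CC1=CC[C@@H](C(C)=C)CC1=O | starting material
2 | (5R)-5-(2-chloropropan-2-yl)-2-methylcyclohex-2-en-1-one | CC1=CC[C@@H](C(C)(C)Cl)CC1=O | intermediate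
3 | (1S,6R)-3,7,7-trimethylbicyclo[4.1.0]hept-3-en-2-one | CC1=CC[C@@H]2[C@H](C1=O)C2(C)C | intermediate
4 | lithium (1S,6R)-3,7,7-trimethylbicyclo[4.1.0]hept-2-en-2-olate | [Li+].CC1=C([O-])[C@H]2[C@@H](CC1)C2(C)C | intermediate
5 | (1S,6R)-3,7,7-trimethylbicyclo[4.1.0]hept-2-en-2-yl trifluoromethanesulfonate | CC1=C(OS(=O)(=O)C(F)(F)F)[C@H]2[C@@H](CC1)C2(C)C | intermediate
6 | (1S,6R)-2-ethyl-3,7,7-trimethylbicyclo[4.1.0]hept-2-ene | CC1=C(CC)[C@H]2[C@@H](CC1)C2(C)C | intermediate
7 | acrolein | C=CC=O | starting material
8 | 3-[(1S,2E,3S,6R)-2-ethylidene-3,7,7-trimethylbicyclo[4.1.0]heptan-3-yl]propanal | C/C=C1\[C@H]2[C@@H](CC[C@@]1(C)CCC=O)C2(C)C | intermediate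
9 | (4aS,7R)-1,4a-dimethyl-7-(prop-1-en-2-yl)-1,2,3,4,4a,5,6,7-octahydronaphthalen-2-ol (C3/C4 epimers) | C=C(C)[C@@H]1CC[C@@]2(C)CCC(O)C(C)C2=C1 | intermediate
10 | (4aS,7R)-1,4a-dimethyl-7-(prop-1-en-2-yl)-3,4,4a,5,6,7-hexahydronaphthalen-2(1H)-one (C4 epimers) | C=C(C)[C@@H]1CC[C@@]2(C)CCC(=O)C(C)C2=C1 | intermediate
11 | (+)-α-cyperone | C=C(C)[C@@H]1CC[C@@]2(C)CCC(=O)C(C)=C2C1 | intermediate
12 | 12-hydroxyeudesma-4,11(13)-dien-3-one | C=C(CO)[C@@H]1CC[C@@]2(C)CCC(=O)C(C)=C2C1 | intermediate
13 | 3-oxoeudesma-4,11(13)-dien-12-al | C=C(C=O)[C@@H]1CC[C@@]2(C)CCC(=O)C(C)=C2C1 | intermediate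
14 | 3-oxoeudesma-4,11(13)-dien-12-oic acid | C=C(C(=O)O)[C@@H]1CC[C@@]2(C)CCC(=O)C(C)=C2C1 | intermediate
15 | methyl 3-oxoeudesma-4,11(13)-dien-12-oate | C=C(C(=O)OC)[C@@H]1CC[C@@]2(C)CCC(=O)C(C)=C2C1 | intermediate
16 | methyl 3β-hydroxyeudesma-4,11(13)-dien-12-oate | C=C(C(=O)OC)[C@@H]1CC[C@@]2(C)CC[C@H](O)C(C)=C2C1 | intermediate
17 | angelic acid [(Z)-2-methylbut-2-enoic acid] | C/C=C(/C)C(=O)O | starting material
18 | angelic 2,4,6-trichlorobenzoic anhydride | C/C=C(/C)C(=O)OC(=O)c1c(Cl)cc(Cl)cc1Cl | intermediate
19 | methyl 3β-angeloyloxyeudesma-4,11(13)-dien-12-oate | C=C(C(=O)OC)[C@@H]1CC[C@@]2(C)CC[C@H](OC(=O)/C(C)=C\C)C(C)=C2C1 | intermediate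
20 | methyl 3β-angeloyloxy-5α-hydroperoxyeudesma-4(15),11(13)-dien-12-oate | C=C(C(=O)OC)[C@@H]1CC[C@@]2(C)CC[C@H](OC(=O)/C(C)=C\C)C(=C)[C@]2(OO)C1 | target

Total step count: 12. Longest linear sequence: 12 steps (1 → 20).

Steps most likely to fail

Step 5.
- What may go wrong: the cyclopropane may open in the first zwitterion before the proton shift. At the C11 cation stage, chloride capture or loss of the C7 proton may compete. The freed isopropenyl group may undergo a further ene reaction with leftover acrolein.
- Fallback (known chemistry; ring A is built by a chiral-imine Michael addition and a Robinson-type aldol closure instead): it sets out from 1 and comes back at 11. Compound 1 is reduced in the conjugate sense with LiBH(s-Bu)3 and protonated to (+)-dihydrocarvone F1. Condensation with (R)-1-phenylethylamine (toluene, water separator) gives imine F2. Its secondary enamine tautomer adds to pent-1-en-3-one through the more substituted α-carbon, on the face dictated by the auxiliary, to give keto imine F3. Aqueous AcOH hydrolyses this to diketone F4, and NaOMe in MeOH closes ring A by aldol condensation to 11.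

Step 12.
- What may go wrong: hydrogen abstraction from C6 instead of C15 (oxygen then ends on C4), some β-face attack, and decay of the allylic hydroperoxide during purification.
- Fallback (a temporary directing ester and a protected peroxide, with the angelate put on last): it sets out from 16 and comes back at 20. Compound 16 is acylated with (CF3CO)2O/pyridine to trifluoroacetate F5, whose stronger electron pull at C3 should raise the preference for abstraction from the geminal C15 methyl group. Photooxygenation as in step 12 gives hydroperoxide F6, and t-BuMe2SiOTf/2,6-lutidine gives silyl peroxide F7. NaHCO3 in MeOH removes the trifluoroacetate to give alcohol F8. Acylation with mixed anhydride 18 gives angelate F9, and HF·pyridine frees the hydroperoxide 20.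

Step 7.
- What may go wrong: sluggish or unselective allylic oxidation (abstraction of the C7 hydrogen, attack at the γ positions of the enone) and selenium residues that are hard to remove.
- Fallback (ene-type chlorination, then N-oxide oxidation of the halide): it sets out from 11 and comes back at 13. HOCl made from Ca(OCl)2 and CO2 in CH2Cl2/H2O chlorinates only the isopropenyl group, with shift of the double bond, to give allylic chloride F10. N-methylmorpholine N-oxide in MeCN (Kornblum-type oxidation) turns F10 into enal 13.

Further compounds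
F1 | step 5 | (2R,5R)-dihydrocarvone | C[C@@H]1CC[C@@H](C(C)=C)CC1=O
F2 | step 5 | imine of dihydrocarvone and (R)-1-phenylethylamine (C10 labile) | CC1CC[C@@H](C(C)=C)CC1=N[C@H](C)c1ccccc1
F3 | step 5 | keto imine from Michael addition to pent-1-en-3-one | C=C(C)[C@@H]1CC[C@@](C)(CCC(=O)CC)C(=N[C@H](C)c2ccccc2)C1
F4 | step 5 | (2S,5R)-2-methyl-2-(3-oxopentyl)-5-(prop-1-en-2-yl)cyclohexan-1-one | C=C(C)[C@@H]1CC[C@@](C)(CCC(=O)CC)C(=O)C1
F5 | step 12 | methyl 3β-trifluoroacetoxyeudesma-4,11(13)-dien-12-oate | C=C(C(=O)OC)[C@@H]1CC[C@@]2(C)CC[C@H](OC(=O)C(F)(F)F)C(C)=C2C1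
F6 | step 12 | methyl 3β-trifluoroacetoxy-5α-hydroperoxyeudesma-4(15),11(13)-dien-12-oate | C=C(C(=O)OC)[C@@H]1CC[C@@]2(C)CC[C@H](OC(=O)C(F)(F)F)C(=C)[C@]2(OO)C1
F7 | step 12 | tert-butyldimethylsilyl peroxide of F6 | C=C(C(=O)OC)[C@@H]1CC[C@@]2(C)CC[C@H](OC(=O)C(F)(F)F)C(=C)[C@]2(OO[Si](C)(C)C(C)(C)C)C1
F8 | step 12 | methyl 3β-hydroxy-5α-(tert-butyldimethylsilylperoxy)eudesma-4(15),11(13)-dien-12-oate | C=C(C(=O)OC)[C@@H]1CC[C@@]2(C)CC[C@H](O)C(=C)[C@]2(OO[Si](C)(C)C(C)(C)C)C1
F9 | step 12 | methyl 3β-angeloyloxy-5α-(tert-butyldimethylsilylperoxy)eudesma-4(15),11(13)-dien-12-oate | C=C(C(=O)OC)[C@@H]1CC[C@@]2(C)CC[C@H](OC(=O)/C(C)=C\C)C(=C)[C@]2(OO[Si](C)(C)C(C)(C)C)C1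
F10 | step 7 | 12-chloroeudesma-4,11(13)-dien-3-one | C=C(CCl)[C@@H]1CC[C@@]2(C)CCC(=O)C(C)=C2C1
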